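**Retrosynthetic overview**

- The quinone ring is read as two pieces. C1–C4 (C1=O, C2–OH, C3–CH3, C4=O) are a squaric acid unit that carries the methyl group. C5–C6 (C5–OH, C6–chain) are a 2-methoxyvinyl unit with the nonadec-14-enyl chain on its α-carbon.
- Target ⇐ hydrolysis of both vinylogous methyl esters of the 2,5-dimethoxyquinone ⇐ oxidation of the hexasubstituted hydroquinone ⇐ thermal ring expansion of a 4-hydroxy-4-(2-methoxyvinyl)cyclobutenone. This step makes the C4–C5 bond and the only ring, the six-membered carbocycle.
- Cyclobutenone ⇐ 3-methoxy-4-methylcyclobutenedione (dimethyl squarate + MeLi) + the β-lithio enol ether from a (Z)-2-bromo enol ether (bond C1–C6).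
- Bromo enol ether ⇐ (E)-icos-15-enal (Wittig methoxymethylenation, then Br2/DBU) ⇐ 15-pentadecanolide + pentyl phenyltetrazolyl sulfone (Julia–Kocienski olefination sets the E-alkene).

Key step: step 11

Remark: the target has no stereocentre. Its only stereo-element is the (E)-C14′=C15′ alkene of the side chain, so "single enantiomer" is taken to mean this single geometric isomer.

**Route**

Step 1
Reactants: 1 1-phenyl-1H-tetrazole-5-thiol; 2 1-bromopentane
Product: 3 5-(pentylsulfanyl)-1-phenyl-1H-tetrazole
Conditions: K2CO3, acetone, reflux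
Reagents that add atoms: none
Why: SN2 S-alkylation of the soft thiolate by a primary bromide should be clean and selective for sulfur.

Step 2
Reactants: 3 5-(pentylsulfanyl)-1-phenyl-1H-tetrazole
Product: 4 5-(pentylsulfonyl)-1-phenyl-1H-tetrazole
Conditions: 30% H2O2, (NH4)6Mo7O24·4H2O (cat.), EtOH, 0 °C → rt
Reagents that add atoms: hydrogen peroxide, OO
Why: Molybdate-catalysed peroxide oxidation takes the sulfide through the sulfoxide to the sulfone without touching the tetrazole, the standard preparation of Julia–Kocienski sulfones.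

Step 3
Reactants: 5 15-pentadecanolide
Product: 6 methyl 15-hydroxypentadecanoate
Conditions: MeOH, H2SO4 (cat.), reflux
Reagents that add atoms: methanol, CO
Why: Acid-catalysed transesterification in methanol as solvent opens the unstrained macrolactone to the hydroxy ester, driven by the large excess of methanol.

Step 4
Reactants: 6 methyl 15-hydroxypentadecanoate
Product: 7 methyl 15-oxopentadecanoate
Conditions: TEMPO (cat.), PhI(OAc)2, CH2Cl2, rt
Reagents that add atoms: none
Why: Oxoammonium-mediated (TEMPO/diacetoxyiodobenzene) oxidation stops at the aldehyde for a primary alcohol and leaves the ester alone.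

Step 5
Reactants: 7 methyl 15-oxopentadecanoate; 4 5-(pentylsulfonyl)-1-phenyl-1H-tetrazole
Product: 8 methyl (E)-icos-15-enoate
Conditions: 4, KHMDS, DME, −60 °C; then 7, −60 °C → rt; H2O
Reagents that add atoms: none
Why: Julia–Kocienski olefination: the potassium anion of the phenyltetrazolyl sulfone adds to the unbranched aldehyde through the anti β-alkoxy sulfone, and Smiles rearrangement with anti-elimination should give mainly the (E)-alkene, while the remote ester is not attacked at this temperature (any Z isomer would be removed on AgNO3-impregnated silica).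

Step 6
Reactants: 8 methyl (E)-icos-15-enoate
Product: 9 (E)-icos-15-enal
Conditions: DIBAL-H (1.05 equiv), CH2Cl2, −78 °C; MeOH, aq. Rochelle salt
Reagents that add atoms: none
Why: Partial DIBAL-H reduction of a methyl ester: the aluminium hemiacetal is stable at −78 °C and releases the aldehyde only on work-up, and the isolated alkene is inert.

Step 7
Reactants: 9 (E)-icos-15-enal; 10 (methoxymethyl)triphenylphosphonium chloride
Product: 11 (16E)-1-methoxyhenicosa-1,16-diene (mixture of 1E and 1Z isomers)
Conditions: 10, KOtBu, THF, 0 °C; then 9, 0 °C → rt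
Reagents that add atoms: none
Why: Wittig methoxymethylenation with the non-stabilised ylide gives the one-carbon homologated enol ether, and its E/Z mixture is of no consequence because both isomers converge in step 8.

Step 8
Reactants: 11 (16E)-1-methoxyhenicosa-1,16-diene
Product: 13 (1Z,16E)-2-bromo-1-methoxyhenicosa-1,16-diene (Br cis to OMe), via 1,2-dibromide 12 (not isolated)
Conditions: Br2 (1.0 equiv), CH2Cl2, −78 °C; then DBU, −78 °C → rt
Reagents that add atoms: bromine, BrBr
Why: Bromination–dehydrobromination of an enol ether: the enol ether adds bromine far faster than the isolated alkene, so one equivalent at −78 °C should react only at C1=C2, and amine-induced loss of HBr from the α-bromo ether through its oxocarbenium ion gives the 2-bromo enol ether, expected mainly as the Z isomer (purified on base-washed silica).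

Step 9
Reactants: 14 dimethyl squarate; 15 methyllithium
Product: 18 3-methoxy-4-methylcyclobut-3-ene-1,2-dione, via lithium alkoxide 16 (not isolated), via trifluoroacetate 17 (not isolated)
Conditions: THF, −78 °C; then (CF3CO)2O, −78 °C; then H2O, → rt
Reagents that add atoms: water, O
Why: 1,2-Addition of MeLi to one squarate carbonyl, O-trifluoroacetylation, ionisation to the methoxy-stabilised cyclobutenyl cation and hydrolysis at the methoxy-bearing terminus with loss of methanol is the standard conversion of a squarate ester into a 3-alkoxy-4-alkylcyclobutenedione.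

Step 10
Reactants: 13 (1Z,16E)-2-bromo-1-methoxyhenicosa-1,16-diene; 18 3-methoxy-4-methylcyclobut-3-ene-1,2-dione
Product: 20 4-hydroxy-3-methoxy-4-[(1Z,16E)-1-methoxyhenicosa-1,16-dien-2-yl]-2-methylcyclobut-2-en-1-one (racemic), via vinyllithium 19 (not isolated)
Conditions: 13, t-BuLi (2 equiv), THF, −78 °C; then 18, −78 °C; pH 7 buffer
Reagents that add atoms: none
Why: Bromine–lithium exchange with retention gives the vinyllithium with lithium cis to the methoxy group (internally coordinated and slow to lose LiOMe at −78 °C), which should add 1,2 to the more electrophilic carbonyl of 18, the one next to the methoxy-bearing carbon and outside the vinylogous ester conjugation, giving the tertiary carbinol as a racemate whose stereocentre is erased in step 11.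

Step 11
Reactants: 20 4-hydroxy-3-methoxy-4-[(1Z,16E)-1-methoxyhenicosa-1,16-dien-2-yl]-2-methylcyclobut-2-en-1-one
Product: 23 3,6-dimethoxy-2-methyl-5-[(E)-nonadec-14-enyl]benzene-1,4-diol, via dienylketene 21 (not isolated), via cyclohexadienone 22 (not isolated)
Conditions: toluene (degassed), 110 °C, Ar
Reagents that add atoms: none
Why: Heating opens the C1–C4 bond of the cyclobutenone in a conrotatory 4π electrocyclic reaction to dienylketene 21, and a 6π electrocyclisation then joins the ketene carbon to the methoxy-bearing vinyl carbon (target C4–C5) to give dienone 22, which enolises to the aromatic hydroquinone 23. The closest known reaction type is the thermal ring expansion of 4-alkenyl-4-hydroxycyclobutenones to hydroquinones (Moore rearrangement). The six-membered carbocycle is closed by a thermally allowed disrotatory 6π electrocyclisation of the (Z)-configured dienylketene. No stereocentre remains: the carbinol centre of 20 becomes sp2 on ring opening, the C6 centre of 22 is lost on enolisation, and the remote (E)-alkene is not touched. The step needs inward rotation of the vinyl group, which the strong preference of the C4 oxygen donor for outward rotation secures, and it needs the methyl and chain para to each other, which the regiochemistry of step 10 has already fixed. Release of four-ring strain and aromatisation should drive the cascade to completion.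

Step 12
Reactants: 23 3,6-dimethoxy-2-methyl-5-[(E)-nonadec-14-enyl]benzene-1,4-diol
Product: 24 2,5-dimethoxy-3-methyl-6-[(E)-nonadec-14-enyl]cyclohexa-2,5-diene-1,4-dione
Conditions: Ag2O, Na2SO4, Et2O, rt
Reagents that add atoms: none
Why: Silver(I) oxide is the mild standard oxidant for electron-rich hydroquinones and should give the quinone without affecting the alkene or the methyl ethers.

Step 13
Reactants: 24 2,5-dimethoxy-3-methyl-6-[(E)-nonadec-14-enyl]cyclohexa-2,5-diene-1,4-dione
Product: 25 2,5-dihydroxy-3-methyl-6-[(E)-nonadec-14-enyl]cyclohexa-2,5-diene-1,4-dione (target)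
Conditions: 2 M NaOH, MeOH–THF, 50 °C; then 1 M HCl
Reagents that add atoms: sodium hydroxide, [Na+].[OH-]
Why: Hydroxide adds to each methoxy-bearing carbon of the two vinylogous esters and expels methoxide (addition–elimination) to give the stable bis-enolate, which acidification converts into the dihydroxyquinone, and the isolated alkene is inert to these conditions.

**Compound list**

1 | 1-phenyl-1H-tetrazole-5-thiol | Sc1nnnn1-c1ccccc1 | starting material
2 | 1-bromopentane | CCCCCBr | starting material
3 | 5-(pentylsulfanyl)-1-phenyl-1H-tetrazole | CCCCCSc1nnnn1-c1ccccc1 | intermediate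
4 | 5-(pentylsulfonyl)-1-phenyl-1H-tetrazole | CCCCCS(=O)(=O)c1nnnn1-c1ccccc1 | intermediate
5 | 15-pentadecanolide | O=C1CCCCCCCCCCCCCCO1 | starting material
6 | methyl 15-hydroxypentadecanoate | COC(=O)CCCCCCCCCCCCCCO | intermediate
7 | methyl 15-oxopentadecanoate | COC(=O)CCCCCCCCCCCCCC=O | intermediate
8 | methyl (E)-icos-15-enoate | COC(=O)CCCCCCCCCCCCC/C=C/CCCC | intermediate
9 | (E)-icos-15-enal | O=CCCCCCCCCCCCCC/C=C/CCCC | intermediate
10 | (methoxymethyl)triphenylphosphonium chloride | [Cl-].COC[P+](c1ccccc1)(c1ccccc1)c1ccccc1 | starting material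
11 | (16E)-1-methoxyhenicosa-1,16-diene (1E/1Z mixture) | COC=CCCCCCCCCCCCCC/C=C/CCCC | intermediate
12 | (16E)-1,2-dibromo-1-methoxyhenicos-16-ene (diastereomer mixture, not isolated) | COC(Br)C(Br)CCCCCCCCCCCCC/C=C/CCCC | intermediate
13 | (1Z,16E)-2-bromo-1-methoxyhenicosa-1,16-diene | CO/C=C(\Br)CCCCCCCCCCCCC/C=C/CCCC | intermediate
14 | dimethyl squarate (3,4-dimethoxycyclobut-3-ene-1,2-dione) | COC1=C(OC)C(=O)C1=O | starting material
15 | methyllithium | [Li]C | starting material
16 | lithium 2,3-dimethoxy-1-methyl-4-oxocyclobut-2-en-1-olate (racemic, not isolated) | COC1=C(OC)C(C)(O[Li])C1=O | intermediate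
17 | 2,3-dimethoxy-1-methyl-4-oxocyclobut-2-en-1-yl trifluoroacetate (racemic, not isolated) | COC1=C(OC)C(C)(OC(=O)C(F)(F)F)C1=O | intermediate
18 | 3-methoxy-4-methylcyclobut-3-ene-1,2-dione | COC1=C(C)C(=O)C1=O | intermediate
19 | [(1E,16E)-1-methoxyhenicosa-1,16-dien-2-yl]lithium (Li cis to OMe, not isolated) | [Li]/C(CCCCCCCCCCCCC/C=C/CCCC)=C\OC | intermediate
20 | 4-hydroxy-3-methoxy-4-[(1Z,16E)-1-methoxyhenicosa-1,16-dien-2-yl]-2-methylcyclobut-2-en-1-one (racemic) | O=C1C(C)=C(OC)C1(O)/C(CCCCCCCCCCCCC/C=C/CCCC)=C\OC | intermediate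
21 | (3Z,5Z,19E)-4-hydroxy-3-methoxy-5-(methoxymethylidene)-2-methyltetracosa-1,3,19-trien-1-one (dienylketene, not isolated) | O=C=C(C)/C(OC)=C(/O)\C(CCCCCCCCCCCCC/C=C/CCCC)=C/OC | intermediate
22 | 4-hydroxy-3,6-dimethoxy-2-methyl-5-[(E)-nonadec-14-enyl]cyclohexa-2,4-dien-1-one (racemic, not isolated) | O=C1C(C)=C(OC)C(O)=C(CCCCCCCCCCCCC/C=C/CCCC)C1OC | intermediate
23 | 3,6-dimethoxy-2-methyl-5-[(E)-nonadec-14-enyl]benzene-1,4-diol | COc1c(C)c(O)c(OC)c(CCCCCCCCCCCCC/C=C/CCCC)c1O | intermediate
24 | 2,5-dimethoxy-3-methyl-6-[(E)-nonadec-14-enyl]cyclohexa-2,5-diene-1,4-dione | COC1=C(C)C(=O)C(OC)=C(CCCCCCCCCCCCC/C=C/CCCC)C1=O | intermediate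
25 | 2,5-dihydroxy-3-methyl-6-[(E)-nonadec-14-enyl]cyclohexa-2,5-diene-1,4-dione | CCCC/C=C/CCCCCCCCCCCCCC1=C(O)C(=O)C(C)=C(O)C1=O | target

**Step count**

Total: 13 steps. Longest linear sequence: 10 steps (steps 3, 4, 5, 6, 7, 8, 10, 11, 12, 13, from 15-pentadecanolide).

**Steps most likely to fail**

Step 11. The dienylketene may be diverted before the 6π closure, by lactonisation onto the enol oxygen after the wrong sense of rotation or by intermolecular capture, and the enol ether may be lost at 110 °C, so that the ring does not close cleanly. The fallback gives up the electrocyclic ring construction and places the chain on a preformed quinone by decarboxylative radical alkylation. It sets out from 8 and comes back at 24. Ester 8 is saponified (LiOH, THF–H2O) to (E)-icos-15-enoic acid F10. Commercial 1,2,4,5-tetramethoxybenzene F11 is lithiated (n-BuLi, TMEDA, THF, 0 °C) and methylated (MeI) to 1,2,4,5-tetramethoxy-3-methylbenzene F12. Oxidative demethylation with ceric ammonium nitrate (MeCN–H2O, 0 °C) gives 2,5-dimethoxy-3-methylcyclohexa-2,5-diene-1,4-dione F13. Silver-catalysed persulfate decarboxylation of F10 (AgNO3 cat., K2S2O8, MeCN–H2O, 65 °C) in the presence of F13 should put the nonadec-14-enyl radical on the only free ring position and give 24.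

Step 8. Bromine may also add to the remote C16=C17 alkene, and the geometry of the dehydrobromination may be poorly controlled. The fallback completes and purifies the bromo enol ether before the alkene exists. It sets out from 6 and comes back at 13. Alcohol 6 is silylated (TBSCl, imidazole, DMF) to methyl 15-(tert-butyldimethylsilyloxy)pentadecanoate F1. DIBAL-H at −78 °C gives 15-(tert-butyldimethylsilyloxy)pentadecanal F2. Wittig reaction with the ylide from 10 gives tert-butyl[(16-methoxyhexadec-15-en-1-yl)oxy]dimethylsilane F3. Bromination (Br2, CH2Cl2, −78 °C) gives tert-butyl[(15,16-dibromo-16-methoxyhexadecyl)oxy]dimethylsilane F4, which is not isolated, and DBU gives {[(15Z)-15-bromo-16-methoxyhexadec-15-en-1-yl]oxy}(tert-butyl)dimethylsilane F5. Desilylation with TBAF gives (15Z)-15-bromo-16-methoxyhexadec-15-en-1-ol F6. Non-acidic Parikh–Doering oxidation (SO3·pyridine, DMSO, i-Pr2NEt) gives (15Z)-15-bromo-16-methoxyhexadec-15-enal F7. Julia–Kocienski olefination of F7 with the potassium anion of 4 (KHMDS, DME, −60 °C) gives 13.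

Step 10. After a successful addition, the tertiary allylic hydroxyl may ionise and the enol ether may hydrolyse during aqueous work-up and chromatography of 20, with collapse to an enal. The fallback never liberates the free carbinol. It sets out from 13 and 18 and comes back at 23. The lithium alkoxide formed from 19 and 18 is captured at −78 °C with chlorotrimethylsilane to give 3-methoxy-4-[(1Z,16E)-1-methoxyhenicosa-1,16-dien-2-yl]-2-methyl-4-(trimethylsilyloxy)cyclobut-2-en-1-one F8. F8 is filtered through basic alumina and heated in degassed toluene at 110 °C, where the same ring opening and 6π closure should give 3,6-dimethoxy-2-methyl-5-[(E)-nonadec-14-enyl]-4-(trimethylsilyloxy)phenol F9. Buffered fluoride (TBAF, AcOH, THF, 0 °C) then returns 23.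

**Further compounds**

F1 | step 8 | methyl 15-(tert-butyldimethylsilyloxy)pentadecanoate | COC(=O)CCCCCCCCCCCCCCO[Si](C)(C)C(C)(C)C
F2 | step 8 | 15-(tert-butyldimethylsilyloxy)pentadecanal | O=CCCCCCCCCCCCCCCO[Si](C)(C)C(C)(C)C
F3 | step 8 | tert-butyl[(16-methoxyhexadec-15-en-1-yl)oxy]dimethylsilane (E/Z mixture) | COC=CCCCCCCCCCCCCCCO[Si](C)(C)C(C)(C)C
F4 | step 8 | tert-butyl[(15,16-dibromo-16-methoxyhexadecyl)oxy]dimethylsilane | COC(Br)C(Br)CCCCCCCCCCCCCCO[Si](C)(C)C(C)(C)C
F5 | step 8 | {[(15Z)-15-bromo-16-methoxyhexadec-15-en-1-yl]oxy}(tert-butyl)dimethylsilane | CO/C=C(\Br)CCCCCCCCCCCCCCO[Si](C)(C)C(C)(C)C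
F6 | step 8 | (15Z)-15-bromo-16-methoxyhexadec-15-en-1-ol | CO/C=C(\Br)CCCCCCCCCCCCCCO
F7 | step 8 | (15Z)-15-bromo-16-methoxyhexadec-15-enal | CO/C=C(\Br)CCCCCCCCCCCCCC=O
F8 | step 10 | 3-methoxy-4-[(1Z,16E)-1-methoxyhenicosa-1,16-dien-2-yl]-2-methyl-4-(trimethylsilyloxy)cyclobut-2-en-1-one (racemic) | O=C1C(C)=C(OC)C1(O[Si](C)(C)C)/C(CCCCCCCCCCCCC/C=C/CCCC)=C\OC
F9 | step 10 | 3,6-dimethoxy-2-methyl-5-[(E)-nonadec-14-enyl]-4-(trimethylsilyloxy)phenol | COc1c(C)c(O)c(OC)c(CCCCCCCCCCCCC/C=C/CCCC)c1O[Si](C)(C)C
F10 | step 11 | (E)-icos-15-enoic acid | OC(=O)CCCCCCCCCCCCC/C=C/CCCC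
F11 | step 11 | 1,2,4,5-tetramethoxybenzene | COc1cc(OC)c(OC)cc1OC
F12 | step 11 | 1,2,4,5-tetramethoxy-3-methylbenzene | COc1cc(OC)c(OC)c(C)c1OC
F13 | step 11 | 2,5-dimethoxy-3-methylcyclohexa-2,5-diene-1,4-dione | COC1=CC(=O)C(OC)=C(C)C1=O
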